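**Two neighbours.** If you set the zeta flask beside the north run, they look nearly the same: [incoming ligand] is 0.100 M against 0.081 M, and the other charges match.

all flasks: starting complex 0.20 M
- north: incoming ligand 0.081 M; leaving ligand 1 M; run made earlier
- south: incoming ligand 0.20 M; leaving ligand 1 M; run made earlier
- north-west: incoming ligand 0.55 M; leaving ligand 1 M; run made earlier
- zeta: incoming ligand 0.100 M; leaving ligand 1.00 M; time 2.5 h
- theta: incoming ligand 0.160 M; leaving ligand 1.00 M; time 2.5 h
- alpha: incoming ligand 0.500 M; leaving ligand 1.00 M; time 2.5 h

| run | time / h | complex with one exchanged / % | starting complex / % |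
|---|---|---|---|
| north | 0.333 | 18.0 | 69.4 |
| north | 0.833 | 16.5 | 67.2 |
| north | 1.50 | 13.9 | 66.9 |
| north | 2.50 | 10.3 | 63.4 |
| south | 0.667 | 16.4 | 38.8 |
| south | 1.33 | 13.6 | 39.2 |
| south | 2.00 | 11.1 | 38.2 |
| south | 2.50 | 13.1 | 36.1 |
| north-west | 0.200 | 5.0 | 6.1 |
| north-west | 0.500 | 0.5 | 0 |
| north-west | 1.00 | 0.4 | 0 |
| north-west | 2.50 | 0.1 | 0 |

(scatter of a reading: 1 percentage point)

- the analysis behind the earlier runs scatters by 1 percentage point, standard deviation

- amount of complex with one exchanged at the end, in percent of the starting complex charged, for each flask in turn (zeta, theta, alpha)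

**Ligand used.** At north's first reading 30.6 % of the starting complex has reacted, and 18.0 % stands as complex with one exchanged. Count the rest as complex with two exchanged. The ligand taken is then 43.2 % of the complex charged, against a charge of 40.5 %. So, within the scatter of these figures, I take the incoming ligand, the limiting reagent, as used up in north by 0.333 h.

**Fade constant.** North's first and last readings give 0.258 h⁻¹ for the fade constant, the first-order rate at which complex with one exchanged is lost once the incoming ligand is used up. With ligand in excess, north-west loses it much faster: its readings give 7.68 h⁻¹.

**My reckoning.** Carry south's first reading back to north's first time with the fade constant. You get 17.9 %, against north's 18.0 %. The height matches within the scatter, although south has more ligand. Zeta and theta lie between these charges, so I give both the same height and the same fade, which ends them near 10.3 %. Alpha keeps 0.100 M of ligand beyond two equivalents. Scaled to that, the fast rate is 5.12 h⁻¹, so I expect alpha near zero, like north-west.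

**The forecast.** It gives 11.6 %, 11.7 % and 0.2 %, and it has complex with one exchanged fade “roughly first order with k ≈ 0.2 h⁻¹” once the incoming ligand is used up. For zeta it stands 1.3 percentage points above my figure.

**The flask.** Zeta ends at 11.2 %, theta at 11.7 % and alpha at <0.001 %.

    starting complex + incoming ligand → leaving ligand + complex with one exchanged (k = 49.0 M⁻¹ h⁻¹)
    complex with one exchanged + incoming ligand → leaving ligand + complex with two exchanged (k = 120 M⁻¹ h⁻¹)
    complex with one exchanged → over-reaction product (k = 0.260 h⁻¹)
    starting complex ⇌ dormant form (K = 1.40, k = 0.0310 h⁻¹)

In zeta the incoming ligand stands at 0 % after 1.25 h, and complex with one exchanged goes from 15.5 % there to 11.2 % at 2.50 h. The fade constant gives 11.2 % for that stretch. Carried on theta from 11.7 % at 2.50 h to 25.0 h, it gives 0.0355 %, and theta holds 0.0337 %.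

The earlier runs and the new flask stem from a simulated flask on assumed constants; scatter was added.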